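**Retrosynthetic overview**
1. 7 ⇒ 5: free the two 4-OH groups by cleaving only the central, hindered O–CH3 of each 3,4,5-trimethoxyphenyl ring.
2. 5 ⇒ 2: key disconnection. The two aryl C5–OMe bonds are made directly from C5–H by ortho-lithiation followed by a new oxidative C–O coupling on copper.
3. 2 ⇒ 1: four O–CH3 bonds (Williamson) on meso-nordihydroguaiaretic acid (NDGA).
4. No ring is formed. Both benzene rings and the meso-2,3-dimethylbutane chain, with both stereocentres, are bought in 1 and never touched.

Assumption: the SMILES decodes to (2R,3S) with two identical arms, so the target is the achiral meso compound. "Single enantiomer" is therefore read as "single meso diastereomer, free of the rac isomer". Commercial NDGA from creosote bush (masoprocol) is this meso form.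

**Step 1**
Reactants: 1 meso-NDGA
Product: 2 tetra-O-methyl-NDGA = meso-(2R,3S)-1,4-bis(3,4-dimethoxyphenyl)-2,3-dimethylbutane
Conditions: MeI (6 equiv), K2CO3 (6 equiv), degassed DMF, N2, rt, 16 h
Reagents that add atoms: iodomethane, CI
Why: Williamson ether synthesis in which the four phenoxides attack MeI by SN2 under N2 so the catecholates are not air-oxidised, and the two unactivated stereocentres of 1 are carried through unchanged.

**Step 2**
Reactants: 2 tetra-O-methyl-NDGA
Product: 5 meso-(2R,3S)-1,4-bis(3,4,5-trimethoxyphenyl)-2,3-dimethylbutane, via dilithio arene 3 (not isolated), via dilithium bis(methoxycuprate) 4 (not isolated)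
Conditions: n-BuLi (2.4 equiv), TMEDA (2.4 equiv), Et2O, 0 °C → rt, 4 h; cannulate into CuOMe (2.6 equiv, from CuCl + LiOMe, THF, 0 °C), –60 °C, 30 min; chloranil (2.6 equiv), THF, –78 → –20 °C; 1 M HCl work-up
Reagents that add atoms: lithium methoxide, [Li+].[O-]C
Why: Proposed new method: directed ortho-metalation puts lithium on each ring next to the 4-OMe at the open C5 position, because C2 is blocked by the branched side chain. ArLi then adds to CuOMe to give the 1:1 heterocuprate Li[ArCu(OMe)] of monovalent copper. Chloranil removes two electrons to give an aryl(methoxy) species of trivalent copper, held monomeric by TMEDA and the neighbouring OMe. This species undergoes fast C–O reductive elimination to ArOMe, while the 1:1:1 Ar/Cu/OMe ratio and the low temperature hold back biaryl coupling and β-hydride loss from Cu–OCH3. The closest known reaction types are the chloranil oxidation of lithium amidocuprates to arylamines and the Chan–Lam etherification; alkoxide partners have not been shown in cuprate oxidation. No stereocentre is involved.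

**Step 3**
Reactants: 5 meso-1,4-bis(3,4,5-trimethoxyphenyl)-2,3-dimethylbutane
Product: 7 target = meso-(2R,3S)-4,4'-(2,3-dimethylbutane-1,4-diyl)bis(2,6-dimethoxyphenol), via bis(aryloxydichloroborane) 6 (not isolated)
Conditions: BCl3 (1 M in CH2Cl2, 2.4 equiv), CH2Cl2, –10 °C → rt, 3 h; H2O
Reagents that add atoms: none
Why: Lewis-acid cleavage of a hindered aryl methyl ether, in which the central OMe of each 1,2,3-trimethoxyarene is twisted out of conjugation and so is the most basic and most strained site, BCl3 binds there and chloride removes that methyl by SN2, the resulting ArOBCl2 (chelated by a flanking OMe) resists further cleavage at rt, and the stereocentres are untouched.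

**Compound list**
1 | meso-nordihydroguaiaretic acid, (2R,3S)-1,4-bis(3,4-dihydroxyphenyl)-2,3-dimethylbutane | Oc1ccc(C[C@@H](C)[C@@H](C)Cc2ccc(O)c(O)c2)cc1O | starting material
2 | tetra-O-methyl-NDGA, meso-(2R,3S)-1,4-bis(3,4-dimethoxyphenyl)-2,3-dimethylbutane | COc1ccc(C[C@@H](C)[C@@H](C)Cc2ccc(OC)c(OC)c2)cc1OC | intermediate
3 | dilithio arene, meso-(2R,3S)-1,4-bis(3-lithio-4,5-dimethoxyphenyl)-2,3-dimethylbutane | COc1cc(C[C@@H](C)[C@@H](C)Cc2cc(OC)c(OC)c([Li])c2)cc([Li])c1OC | intermediate
4 | dilithium bis(methoxycuprate), each ring carrying a Cu(OMe) ate unit in place of Li, meso | COc1cc(C[C@@H](C)[C@@H](C)Cc2cc(OC)c(OC)c([Cu-]OC)c2)cc([Cu-]OC)c1OC.[Li+].[Li+] | intermediate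
5 | meso-(2R,3S)-1,4-bis(3,4,5-trimethoxyphenyl)-2,3-dimethylbutane | COc1cc(C[C@@H](C)[C@@H](C)Cc2cc(OC)c(OC)c(OC)c2)cc(OC)c1OC | intermediate
6 | bis(aryloxydichloroborane), 4-O-BCl2 on each 3,5-dimethoxyphenyl ring, meso | COc1cc(C[C@@H](C)[C@@H](C)Cc2cc(OC)c(OB(Cl)Cl)c(OC)c2)cc(OC)c1OB(Cl)Cl | intermediate
7 | meso-(2R,3S)-4,4'-(2,3-dimethylbutane-1,4-diyl)bis(2,6-dimethoxyphenol) | COc1cc(C[C@@H](C)[C@@H](C)Cc2cc(OC)c(O)c(OC)c2)cc(OC)c1O | target

Total step count: 3. Longest linear sequence: 3.

**Steps most likely to fail**

Step 2, the proposed new step, is the most likely to fail. The risks are incomplete double lithiation, biaryl coupling and simple protonation of the copper species. The fallback uses known chemistry only. It sets out from 2 and passes through the same dilithio arene 3. This is quenched with I2 to give meso-1,4-bis(3-iodo-4,5-dimethoxyphenyl)-2,3-dimethylbutane F2, which is isolated. An Ullmann-type methoxylation (NaOMe, CuI, 1,10-phenanthroline, MeOH/DMF, 110 °C) then comes back to the route at 5.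

Step 3 is the second risk. Some outer OMe cleavage or over-demethylation on either ring would give regioisomeric phenols that are hard to separate. The fallback does not cleave an O–CH3 bond at all. It sets out from 5, and sodium metal in THF reductively cleaves the central aryl C–OMe bond of each ring. This is the known regioselective behaviour of 5-alkyl-1,2,3-trimethoxybenzenes, and it gives the bis(arylsodium) compound F3. Trapping with B(OMe)3 at –78 °C gives the bis(dimethyl boronate) F4. Oxidation with H2O2/NaOH puts the oxygen back as free OH and comes back to the route at 7.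

Step 1 is the least risky. The possible problems are air oxidation of the catecholates to o-quinones and partly methylated mixtures. The fallback sets out from 1 and acetylates it (Ac2O, pyridine) to the air-stable, crystallisable NDGA tetraacetate F1. Treating F1 with MeI/K2CO3 in MeOH–acetone releases each phenoxide slowly by methanolysis, and each one is methylated at once, so free catecholate never builds up. This comes back to the route at 2.

**Further compounds**
F1 | step 1 | NDGA tetraacetate, meso-(2R,3S)-1,4-bis(3,4-diacetoxyphenyl)-2,3-dimethylbutane | CC(=O)Oc1ccc(C[C@@H](C)[C@@H](C)Cc2ccc(OC(C)=O)c(OC(C)=O)c2)cc1OC(C)=O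
F2 | step 2 | meso-(2R,3S)-1,4-bis(3-iodo-4,5-dimethoxyphenyl)-2,3-dimethylbutane | COc1cc(C[C@@H](C)[C@@H](C)Cc2cc(OC)c(OC)c(I)c2)cc(I)c1OC
F3 | step 3 | bis(arylsodium) compound, meso-(2R,3S)-1,4-bis(4-sodio-3,5-dimethoxyphenyl)-2,3-dimethylbutane | COc1cc(C[C@@H](C)[C@@H](C)Cc2cc(OC)c([Na])c(OC)c2)cc(OC)c1[Na]
F4 | step 3 | bis(dimethyl boronate), meso-(2R,3S)-1,4-bis[4-(dimethoxyboryl)-3,5-dimethoxyphenyl]-2,3-dimethylbutane | COc1cc(C[C@@H](C)[C@@H](C)Cc2cc(OC)c(B(OC)OC)c(OC)c2)cc(OC)c1B(OC)OC
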